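**Assumption:** the target has no stereocentre, so "single enantiomer" needs no stereocontrol; 3,4,5-tribromoaniline is taken as a purchasable catalogue compound.

## Retrosynthetic overview

1. 8 ⇒ 6 + "MeS⁺": N1–C2 and C3–S are made together by a sulfenylative 5-endo-dig aminocyclisation of a 1-bromoalkyne. The C–N ring closure is the key step and places Br at C2 at the same time.
2. 6 ⇒ 4 (silver-catalysed desilylative bromination) ⇒ 2 + 3 (Sonogashira coupling at C–I only).
3. 2 ⇒ 1 (ortho-iodination; the two ortho positions of 1 are equivalent, para is blocked).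
4. Ring order: the tribrominated benzene ring is bought; the pyrrole ring is the only ring formed, in the last step.

## Route

Step 1
Reactants: 1 3,4,5-tribromoaniline
Product: 2 3,4,5-tribromo-2-iodoaniline
Conditions: NIS (1.0 equiv, portionwise), TFA (0.2 equiv), MeCN, 0 °C → rt, dark
Reagents that add atoms: N-iodosuccinimide, O=C1CCC(=O)N1I
Why: Electrophilic aromatic iodination is directed by NH2 to the only open activated positions, C2 and C6, which are equivalent by symmetry, and the first iodine slows a second substitution; no stereocentre is formed.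

Step 2
Reactants: 2 3,4,5-tribromo-2-iodoaniline; 3 ethynyltrimethylsilane
Product: 4 3,4,5-tribromo-2-[(trimethylsilyl)ethynyl]aniline
Conditions: PdCl2(PPh3)2 (3 mol%), CuI (3 mol%), Et3N/THF 1:1, degassed, rt
Reagents that add atoms: none
Why: Sonogashira coupling, in which Pd(0) inserts into C–I far faster than into any of the three C–Br bonds at room temperature, and the TMS cap prevents Glaser coupling and premature cyclisation.

Step 3
Reactants: 4 3,4,5-tribromo-2-[(trimethylsilyl)ethynyl]aniline
Product: 6 3,4,5-tribromo-2-(bromoethynyl)aniline, via silver acetylide 5 (not isolated)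
Conditions: NBS (1.05 equiv), AgNO3 (10 mol%), acetone, 0 °C → rt, dark; used promptly
Reagents that add atoms: N-bromosuccinimide, O=C1CCC(=O)N1Br
Why: Silver-catalysed desilylative bromination, in which Ag(I) cleaves the C(sp)–Si bond to acetylide 5 and this is brominated by NBS faster than the strongly deactivated tribromoaniline ring reacts at 0 °C.

Step 4
Reactants: 6 3,4,5-tribromo-2-(bromoethynyl)aniline
Product: 8 2,4,5,6-tetrabromo-3-(methylsulfanyl)-1H-indole, via thiirenium ion 7 (not isolated)
Conditions: Me2S⁺–SMe BF4⁻ (DMTSF, 1.2 equiv), NaHCO3 (2 equiv), CH2Cl2/MeCN, 0 °C → rt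
Reagents that add atoms: dimethyl(methylthio)sulfonium tetrafluoroborate, CS[S+](C)C.F[B-](F)(F)F
Why: Proposed new method: a sulfenylative 5-endo-dig aminocyclisation of a 1-bromoalkyne, in which MeS⁺ transfer from DMTSF gives thiirenium ion 7, the ortho-NH2 can open it only at the bromine-bearing carbon (attack at the aryl-bearing carbon would be 4-exo), and anti C–N bond formation followed by loss of H⁺ to NaHCO3 gives the aromatic indole with Br fixed at C2 and SMe at C3, the bromine lone pairs helping to stabilise the positive charge at the attacked carbon; no stereocentre is formed; the closest known reaction type is the Larock-type electrophilic (iodo- or sulfenyl-) cyclisation of 2-alkynylanilines and the DMTSF-mediated thiomethylative cyclisation of ortho-alkynyl anisoles and thioanisoles, which to my knowledge has not been shown for a 1-haloalkyne carrying a free, electron-poor NH2.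

## Compound list

1 | 3,4,5-tribromoaniline | Nc1cc(Br)c(Br)c(Br)c1 | starting material
2 | 3,4,5-tribromo-2-iodoaniline | Nc1cc(Br)c(Br)c(Br)c1I | intermediate
3 | ethynyltrimethylsilane | C#C[Si](C)(C)C | starting material
4 | 3,4,5-tribromo-2-[(trimethylsilyl)ethynyl]aniline | C[Si](C)(C)C#Cc1c(N)cc(Br)c(Br)c1Br | intermediate
5 | [(6-amino-2,3,4-tribromophenyl)ethynyl]silver | [Ag]C#Cc1c(N)cc(Br)c(Br)c1Br | intermediate (not isolated)
6 | 3,4,5-tribromo-2-(bromoethynyl)aniline | BrC#Cc1c(N)cc(Br)c(Br)c1Br | intermediate
7 | 2-(6-amino-2,3,4-tribromophenyl)-3-bromo-1-methylthiiren-1-ium tetrafluoroborate | C[S+]1C(Br)=C1c1c(N)cc(Br)c(Br)c1Br.F[B-](F)(F)F | intermediate (not isolated)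
8 | 2,4,5,6-tetrabromo-3-(methylsulfanyl)-1H-indole | CSc1c(Br)[nH]c2cc(Br)c(Br)c(Br)c12 | target

## Step count and risks

Total step count: 4. Longest linear sequence: 4 steps (1 → 2 → 4 → 6 → 8).

**Step 4 (proposed new step).** The aniline nitrogen is weakly nucleophilic and the bromoalkyne is an electron-poor π-system, so MeS⁺ transfer may be slow or may go to nitrogen instead. The fallback uses known chemistry only; it sets out from 4 and comes back at 8. The TMS group of 4 is removed with K2CO3 in MeOH to give 3,4,5-tribromo-2-ethynylaniline F1. This is cycloisomerised with catalytic NaAuCl4 in EtOH at rt (or CuI in DMF at 100 °C) to 4,5,6-tribromo-1H-indole F2. C3 is sulfenylated with MeSCl (from MeSSMe and SO2Cl2, CH2Cl2, −78 → 0 °C) to give 4,5,6-tribromo-3-(methylsulfanyl)-1H-indole F3. C2, the only free pyrrole position, is then brominated with NBS (1.0 equiv, CH2Cl2, 0 °C) to give 8.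

**Step 3.** NBS may brominate the free aniline at nitrogen or at the last open ring position (C6) in competition with the acetylide. The fallback masks the nitrogen; it sets out from 4 and comes back at 6. Compound 4 is acylated with trifluoroacetic anhydride and pyridine to 2,2,2-trifluoro-N-{3,4,5-tribromo-2-[(trimethylsilyl)ethynyl]phenyl}acetamide F4. The same NBS/AgNO3 exchange is now run on the deactivated anilide to give N-[3,4,5-tribromo-2-(bromoethynyl)phenyl]-2,2,2-trifluoroacetamide F5. The trifluoroacetyl group is removed with K2CO3 in MeOH/H2O at rt to give 6.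

**Step 2.** The iodide is flanked by NH2 and Br, and any competing insertion into a C–Br bond gives polyalkynylated material that is hard to separate. The fallback drops the alkyne and the palladium step; it sets out from 1 and comes back at 8. Compound 1 is treated with tBuOCl (CH2Cl2, −65 °C), then ethyl (methylthio)acetate, then Et3N (Gassman oxindole synthesis: N-chlorination, azasulfonium salt, ylide, [2,3]-sigmatropic shift to the ortho carbon, both ortho positions being equivalent). This gives ethyl 2-(6-amino-2,3,4-tribromophenyl)-2-(methylsulfanyl)acetate F6 (racemic). Dilute HCl lactamises it to 4,5,6-tribromo-3-(methylsulfanyl)-1,3-dihydro-2H-indol-2-one F7 (racemic; the stereocentre disappears in the next operation). POBr3 with imidazole in 1,2-dichloroethane at 80 °C converts the lactam into the 2-bromoindole 8.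

## Further compounds

F1 | step 4 | 3,4,5-tribromo-2-ethynylaniline | C#Cc1c(N)cc(Br)c(Br)c1Br
F2 | step 4 | 4,5,6-tribromo-1H-indole | Brc1cc2[nH]ccc2c(Br)c1Br
F3 | step 4 | 4,5,6-tribromo-3-(methylsulfanyl)-1H-indole | CSc1c[nH]c2cc(Br)c(Br)c(Br)c12
F4 | step 3 | 2,2,2-trifluoro-N-{3,4,5-tribromo-2-[(trimethylsilyl)ethynyl]phenyl}acetamide | C[Si](C)(C)C#Cc1c(NC(=O)C(F)(F)F)cc(Br)c(Br)c1Br
F5 | step 3 | N-[3,4,5-tribromo-2-(bromoethynyl)phenyl]-2,2,2-trifluoroacetamide | BrC#Cc1c(NC(=O)C(F)(F)F)cc(Br)c(Br)c1Br
F6 | step 2 | ethyl 2-(6-amino-2,3,4-tribromophenyl)-2-(methylsulfanyl)acetate (racemic) | CCOC(=O)C(SC)c1c(N)cc(Br)c(Br)c1Br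
F7 | step 2 | 4,5,6-tribromo-3-(methylsulfanyl)-1,3-dihydro-2H-indol-2-one (racemic) | CSC1C(=O)Nc2cc(Br)c(Br)c(Br)c12
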